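**Retrosynthetic overview**
1. Last ring: the oxa-bridge (tetrahydrofuran-3-one, C8–O–C11) closes by transannular oxa-Michael addition of the C8 tertiary alcohol to a C10/C13 ene-dione; this sets C11.
2. First ring, same flask: the 14-membered carbocycle closes by radical carbonylation, forming C9–C10 and C10–C11 from a primary C9 radical, CO (= C10) and a terminal ynone.
3. The linear precursor is cut at C3=C4: Still–Gennari olefination of a C1–C3/C11–C14 keto aldehyde with a C4–C9 phosphonate made in the flask; this sets the Z alkene.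
4. C4–C9 piece: (R)-2-methylglycidol (C7–C9, C8 stereocentre), CO (= C6) and methyl 2-chloroacrylate, joined by a first radical carbonylation.
5. C1–C3/C11–C14 piece: asymmetric 1,4-addition of an isopropenyl group to 5,6-dihydro-2H-pyran-2-one (C1 stereocentre), then lactone opening by a silyl acetylide.

Locants (carbocycle of the target): C1 (CH bearing isopropenyl), C2, C3=C4(CO2Me), C5, C6(=O), C7, C8(Me)(O), C9, C10(=O), C11(H)(O), C12, C13(=O), C14. The target is 1R, 8R, 11S, with C2 cis to CO2Me (Z) and C7/C12 cis on the furanone.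

Assumption: (R)-2-methylglycidol and potassium isopropenyltrifluoroborate are catalogue compounds, and (R)-BINAP is taken to give the (R)-lactone by analogy with aryl additions (use (S)-BINAP if the sense proves opposite).

**Route**

Step 1
Reactants: 1 5,6-dihydro-2H-pyran-2-one; 2 potassium isopropenyltrifluoroborate
Product: 3 (4R)-4-(prop-1-en-2-yl)oxan-2-one
Conditions: [Rh(C8H12)2]BF4 (3 mol%), (R)-BINAP (3.3 mol%), toluene/H2O 10:1, 105 °C
Reagents that add atoms: none
Why: Rhodium-catalysed asymmetric conjugate addition (Hayashi–Miyaura type) of the alkenyltrifluoroborate to the unsaturated lactone; the (R)-BINAP–rhodium alkenyl species inserts one enantioface of the enoate and sets C1 as R.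

Step 2
Reactants: 3 (4R)-4-(prop-1-en-2-yl)oxan-2-one; 4 ethynyltrimethylsilane
Product: 5 (5R)-7-hydroxy-5-(prop-1-en-2-yl)-1-(trimethylsilyl)hept-1-yn-3-one
Conditions: 4, n-C4H9Li, THF, −78 °C; then 3, −78 °C; AcOH quench
Reagents that add atoms: none
Why: Nucleophilic acyl substitution of the lactone by the lithium acetylide; the lithium lactolate is stable at −78 °C, so only one acetylide adds and the hydroxy ynone is released on quench, with C1 untouched.

Step 3
Reactants: 5 (5R)-7-hydroxy-5-(prop-1-en-2-yl)-1-(trimethylsilyl)hept-1-yn-3-one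
Product: 6 (3R)-5-oxo-3-(prop-1-en-2-yl)-7-(trimethylsilyl)hept-6-ynal
Conditions: Dess–Martin periodinane, pyridine, CH2Cl2, 0 °C to rt
Reagents that add atoms: none
Why: Dess–Martin oxidation of the primary alcohol to the aldehyde under buffered, non-basic conditions that spare the silyl ynone and C1.

Step 4
Reactants: 7 (R)-2-methylglycidol, [(2R)-2-methyloxiran-2-yl]methanol
Product: 8 (2R)-2-methyl-3-(phenylselanyl)propane-1,2-diol
Conditions: PhSeH (1.05 equiv), Et3N (10 mol%), EtOH, 0 °C to rt, Ar
Reagents that add atoms: benzeneselenol, [SeH]c1ccccc1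
Why: Base-catalysed SN2 epoxide opening by the selenolate at the unsubstituted carbon (future C9); the quaternary carbinol centre (future C8) comes unchanged from 7.

Step 5
Reactants: 8 (2R)-2-methyl-3-(phenylselanyl)propane-1,2-diol
Product: 9 (2S)-1-iodo-2-methyl-3-(phenylselanyl)propan-2-ol
Conditions: PPh3, I2, imidazole, CH2Cl2, 0 °C
Reagents that add atoms: iodine, II
Why: Appel-type iodination (Garegg–Samuelsson conditions) of the primary hydroxyl, the tertiary one being too hindered to be activated; a transient epoxide, if formed, is reopened by iodide at CH2, so the C8–O bond and configuration are kept (the descriptor changes by priority only).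

Step 6
Reactants: 9 (2S)-1-iodo-2-methyl-3-(phenylselanyl)propan-2-ol; 10 carbon monoxide; 11 methyl 2-chloroacrylate
Product: 12 methyl (6R)-2-chloro-6-hydroxy-6-methyl-4-oxo-7-(phenylselanyl)heptanoate
Conditions: CO (80 atm), 11 (4 equiv), (n-C4H9)3SnH (1.2 equiv), AIBN (0.2 equiv), PhH (0.02 M), 80 °C
Reagents that add atoms: none
Why: Three-component radical carbonylation followed by Giese addition: the stannyl radical takes iodine about two orders of magnitude faster than the phenylselanyl group, the primary C7 radical traps CO to give the C6 acyl radical, and this nucleophilic radical adds to the chloroacrylate before reduction; C8 is untouched and C4 forms as an inconsequential mixture.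

Step 7
Reactants: 12 methyl (6R)-2-chloro-6-hydroxy-6-methyl-4-oxo-7-(phenylselanyl)heptanoate; 6 (3R)-5-oxo-3-(prop-1-en-2-yl)-7-(trimethylsilyl)hept-6-ynal
Product: 14 methyl (2Z,5R)-2-[(4R)-4-hydroxy-4-methyl-2-oxo-5-(phenylselanyl)pentyl]-7-oxo-5-(prop-1-en-2-yl)-9-(trimethylsilyl)non-2-en-8-ynoate, via phosphonate 13 (not isolated)
Conditions: (CF3CH2O)2P(O)H (1.0 equiv), KN(SiMe3)2 (1.1 equiv), THF, −78 °C; 12, −78 to 0 °C; then KN(SiMe3)2 (0.9 equiv), 18-crown-6, −78 °C; 6, −78 °C
Reagents that add atoms: none
Why: One-pot Michaelis–Becker phosphonylation and Still–Gennari Horner–Wadsworth–Emmons olefination: the potassium phosphite turns the α-chloro ester into phosphonate 13 (by SN2, or by E1cB loss of HCl and phospha-Michael addition β to the ketone, both converging), and the potassium/18-crown-6 carbanion of 13 olefinates the aldehyde under kinetic control (fast, irreversible collapse of the erythro adduct), placing C2 cis to CO2Me (Z); C1 and C8 are untouched.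

Step 8
Reactants: 14 methyl (2Z,5R)-2-[(4R)-4-hydroxy-4-methyl-2-oxo-5-(phenylselanyl)pentyl]-7-oxo-5-(prop-1-en-2-yl)-9-(trimethylsilyl)non-2-en-8-ynoate
Product: 15 methyl (2Z,5R)-2-[(4R)-4-hydroxy-4-methyl-2-oxo-5-(phenylselanyl)pentyl]-7-oxo-5-(prop-1-en-2-yl)non-2-en-8-ynoate
Conditions: (n-C4H9)4NF, AcOH (1:1), THF, −20 to 0 °C
Reagents that add atoms: none
Why: Fluoride-induced protodesilylation of the alkynylsilane, buffered with AcOH so that the β-hydroxy ketone, the skipped enone and the liberated ynone survive.

Step 9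
Reactants: 15 methyl (2Z,5R)-2-[(4R)-4-hydroxy-4-methyl-2-oxo-5-(phenylselanyl)pentyl]-7-oxo-5-(prop-1-en-2-yl)non-2-en-8-ynoate; 10 carbon monoxide
Product: 17 methyl (1R,5Z,8R,12S)-1-methyl-3,10,13-trioxo-8-(prop-1-en-2-yl)-15-oxabicyclo[10.2.1]pentadec-5-ene-5-carboxylate (CNP0163183.1), via macrocyclic enedione 16 (not isolated)
Conditions: CO (80 atm), (n-C4H9)3SnH (1.3 equiv), AIBN (0.3 equiv), PhH (0.002 M), 80 °C; then vent, Et3N (0.2 equiv), rt
Reagents that add atoms: none
Why: Proposed new method: the stannyl radical abstracts the PhSe group to give the primary C9 radical, which at 80 atm CO is carbonylated faster than it is reduced at 2 mM hydride; the nucleophilic C10 acyl radical then adds 14-endo to the unsubstituted β-carbon C11 of the terminal ynone (an ynone that is hydrostannylated first remains a competent acceptor, because ipso addition and loss of the stannyl radical give the same ene-dione), the vinyl radical is reduced to ene-dione 16, and catalytic Et3N lets the C8 hydroxyl add 5-exo across the ring to C11, which is set S (cis to C7) because only the cis-2,5-bridged furanone is unstrained and this α-keto centre can equilibrate; the closest known reactions are tin hydride-mediated carbonylative radical macrocyclisation of ω-iodo acrylates, acyl radical macrocyclisation onto enones, and transannular oxa-Michael closure of furanones.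

**Compound list**
1 | 5,6-dihydro-2H-pyran-2-one | O=C1C=CCCO1 | starting material
2 | potassium isopropenyltrifluoroborate | C=C(C)[B-](F)(F)F.[K+] | starting material
3 | (4R)-4-(prop-1-en-2-yl)oxan-2-one | C=C(C)[C@@H]1CCOC(=O)C1 | intermediate
4 | ethynyltrimethylsilane | C#C[Si](C)(C)C | starting material
5 | (5R)-7-hydroxy-5-(prop-1-en-2-yl)-1-(trimethylsilyl)hept-1-yn-3-one | C=C(C)[C@@H](CC(=O)C#C[Si](C)(C)C)CCO | intermediate
6 | (3R)-5-oxo-3-(prop-1-en-2-yl)-7-(trimethylsilyl)hept-6-ynal | C=C(C)[C@@H](CC(=O)C#C[Si](C)(C)C)CC=O | intermediate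
7 | (R)-2-methylglycidol | C[C@@]1(CO)CO1 | starting material
8 | (2R)-2-methyl-3-(phenylselanyl)propane-1,2-diol | C[C@@](O)(CO)C[Se]c1ccccc1 | intermediate
9 | (2S)-1-iodo-2-methyl-3-(phenylselanyl)propan-2-ol | C[C@@](O)(CI)C[Se]c1ccccc1 | intermediate
10 | carbon monoxide | [C-]#[O+] | starting material
11 | methyl 2-chloroacrylate | C=C(Cl)C(=O)OC | starting material
12 | methyl (6R)-2-chloro-6-hydroxy-6-methyl-4-oxo-7-(phenylselanyl)heptanoate (C2 epimers) | C[C@@](O)(CC(=O)CC(Cl)C(=O)OC)C[Se]c1ccccc1 | intermediate
13 | methyl (6R)-2-[bis(2,2,2-trifluoroethoxy)phosphoryl]-6-hydroxy-6-methyl-4-oxo-7-(phenylselanyl)heptanoate (C2 epimers; potassium salt in the flask) | C[C@@](O)(CC(=O)CC(C(=O)OC)P(=O)(OCC(F)(F)F)OCC(F)(F)F)C[Se]c1ccccc1 | intermediate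
14 | methyl (2Z,5R)-2-[(4R)-4-hydroxy-4-methyl-2-oxo-5-(phenylselanyl)pentyl]-7-oxo-5-(prop-1-en-2-yl)-9-(trimethylsilyl)non-2-en-8-ynoate | C=C(C)[C@@H](CC(=O)C#C[Si](C)(C)C)C/C=C(\C(=O)OC)CC(=O)C[C@@](C)(O)C[Se]c1ccccc1 | intermediate
15 | methyl (2Z,5R)-2-[(4R)-4-hydroxy-4-methyl-2-oxo-5-(phenylselanyl)pentyl]-7-oxo-5-(prop-1-en-2-yl)non-2-en-8-ynoate | C=C(C)[C@@H](CC(=O)C#C)C/C=C(\C(=O)OC)CC(=O)C[C@@](C)(O)C[Se]c1ccccc1 | intermediate
16 | methyl (1Z,4R,7E,11R)-11-hydroxy-11-methyl-6,9,13-trioxo-4-(prop-1-en-2-yl)cyclotetradeca-1,7-diene-1-carboxylate (7Z isomer equally usable) | C=C(C)[C@@H]1C/C=C(\C(=O)OC)CC(=O)C[C@@](C)(O)CC(=O)/C=C/C(=O)C1 | intermediate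
17 | methyl (1R,5Z,8R,12S)-1-methyl-3,10,13-trioxo-8-(prop-1-en-2-yl)-15-oxabicyclo[10.2.1]pentadec-5-ene-5-carboxylate | C=C(C)[C@@H]1C/C=C(\C(=O)OC)CC(=O)C[C@]2(C)CC(=O)[C@H](CC(=O)C1)O2 | target

**Totals**
Total step count: 9. Longest linear sequence: 6 steps (steps 4, 5, 6, 7, 8, 9; the branch through steps 1, 2, 3, 7, 8, 9 is equally long).

**Steps most likely to fail, with fallbacks**

Step 9. The acyl radical may be reduced before it cyclises, may attack C3 of the enoate, or the hydroxyl may close 6-endo on C12 instead of 5-exo on C11. The fallback sets out from 15 and comes back at 17. The oxacycle is closed first by an ionic reaction: PMe3-catalysed intramolecular oxa-Michael addition of the tertiary hydroxyl of 15 to its own terminal ynone at high dilution gives the 13-membered macrocyclic (E)-β-alkoxy enone F1, in which oxygen is already bound to C11. Radical carbonylation of F1 [(Me3Si)3SiH, AIBN, CO 80 atm, PhH, 80 °C] then gives the C10 acyl radical, which closes 5-exo across the ring onto the vinylogous ester (a well-behaved alkene acceptor) and delivers 17 with C11 fixed cis by the bridge.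

Step 6. The risks are incomplete iodine/selenium discrimination, telomerisation of the acrylate, and tin-mediated loss of chlorine from 12. The fallback sets out from 9 and comes back at 13. Methyl propiolate is hydrostannylated [(n-C4H9)3SnH, AIBN, then equilibration] to methyl (E)-3-(tributylstannyl)prop-2-enoate F2. Compound 9 is then acylated by a light-assisted carbonylative Stille coupling with F2 [Pd(PPh3)4, CO, hν], an organopalladium process with no hydride chain, to give methyl (2E,6R)-6-hydroxy-6-methyl-4-oxo-7-(phenylselanyl)hept-2-enoate F3. F3 enters step 7 in place of 12 (with one equivalent of base in all) and is converted there into 13 by phospha-Michael addition.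

Step 7. The risks are that phosphonylation of 12 is not clean (competing oxa-Michael closure of the transient enone ester, retro-aldol cleavage) and that the carbanion attacks the silyl ynone. The fallback sets out from 9 and comes back at 13, which is now isolated, and then 14. The P–C bond is made before the ketone exists: methyl bromoacetate and KP(O)(OCH2CF3)2 give methyl 2-[bis(2,2,2-trifluoroethoxy)phosphoryl]acetate F4 (Michaelis–Becker). Knoevenagel methylenation with paraformaldehyde (piperidine, then acid) gives the vinylphosphonate methyl 2-[bis(2,2,2-trifluoroethoxy)phosphoryl]prop-2-enoate F5. Radical carbonylation of 9 under the step 6 conditions with F5 as acceptor gives 13 by Giese addition of the acyl radical. After purification, 13 is olefinated with 6 in a separate Still–Gennari step [KN(SiMe3)2, 18-crown-6, THF, −78 °C] to give 14.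

**Further compounds**
F1 | step 9 | 13-membered macrocyclic (E)-β-alkoxy enone (C8–O–C11H=C12H–C13=O; 1R, 8R; C9H2SePh retained) | C=C(C)[C@@H]1C/C=C(\C(=O)OC)CC(=O)C[C@](C)(C[Se]c2ccccc2)O/C=C/C(=O)C1
F2 | step 6 | methyl (E)-3-(tributylstannyl)prop-2-enoate | CCCC[Sn](CCCC)(CCCC)/C=C/C(=O)OC
F3 | step 6 | methyl (2E,6R)-6-hydroxy-6-methyl-4-oxo-7-(phenylselanyl)hept-2-enoate | C[C@@](O)(CC(=O)/C=C/C(=O)OC)C[Se]c1ccccc1
F4 | step 7 | methyl 2-[bis(2,2,2-trifluoroethoxy)phosphoryl]acetate | COC(=O)CP(=O)(OCC(F)(F)F)OCC(F)(F)F
F5 | step 7 | methyl 2-[bis(2,2,2-trifluoroethoxy)phosphoryl]prop-2-enoate | C=C(C(=O)OC)P(=O)(OCC(F)(F)F)OCC(F)(F)F
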